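The cyclopentane ring of the bicyclo[3.2.1]octane is cut at both ends of its CH2–CH bridge (C2–C3): bond C1–C2 to the prenyl bridgehead and bond C3–C4 to the methyl bridgehead. What remains, ring C1–C8–C4–C5–C6–C7, is a fully substituted acylphloroglucinol in which C1 and C4 are meta carbons flanking the C8 oxygen. One palladium-catalysed double allylic alkylation with an (E)-bis(methyl carbonate) bridges them, dearomatises the arene, sets C1, C3 and C4 and leaves an isopropenyl group on C3, which is hydrated last. The precursor is the free triphenol bearing methyl, prenyl and isobutyryl groups.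

Key step: step 5

Remark (labels): C1 = bridgehead carrying prenyl, C2 = ring CH2, C3 = ring CH, C4 = bridgehead carrying methyl, C5–C6–C7 = enolised diketone bridge with isobutyryl on C6, C8 = one-carbon ketone bridge. The arene carbons carry the same labels, and exo means on the side of C8.

Remark (assumption): the tricarbonyl unit is written as the C5 enol/C7 ketone tautomer; the tautomers are one compound. Compound 10 and the target have the same spatial arrangement at C3 (substituent exo); the descriptor changes from S to R only through CIP priorities, so no structure needed correction.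

Remark (ligand): both antipodes of the diphosphine are commercial; the antipode that delivers the 1R series is to be fixed in a first run.

Remark (design): the bis-carbonate is made from dimethyl mesaconate so that its E geometry is fixed by the starting material; this geometry is what limits the second alkylation to the five-membered closure.

Step 1
Reactants: 1 2,4,6-trihydroxytoluene; 2 isobutyryl chloride
Product: 3 1-(2,4,6-trihydroxy-3-methylphenyl)-2-methylpropan-1-one
Conditions: AlCl3 (3.5 equiv), PhNO2/CH2Cl2, 0 °C to rt; aq. HCl
Reagents that add atoms: none
Why: Friedel–Crafts acylation of the very electron-rich triphenol occurs at one of its two equivalent free ring carbons, and the aluminium-chelated aryl ketone that forms is deactivated against a second acylation.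

Step 2
Reactants: 3 1-(2,4,6-trihydroxy-3-methylphenyl)-2-methylpropan-1-one; 4 prenyl bromide
Product: 5 2-methyl-1-[2,4,6-trihydroxy-3-methyl-5-(3-methylbut-2-en-1-yl)phenyl]propan-1-one
Conditions: 4 (1.0 equiv, slow addition), 10% aq. KOH, 0 °C
Reagents that add atoms: none
Why: C-alkylation of the ambident acylphloroglucinolate by the soft allylic bromide in water (SN2, then tautomerisation back to the arene) goes to the only ring carbon that still bears hydrogen, and one equivalent of bromide at 0 °C limits O-alkylation and a second, dearomatising prenylation.

Step 3
Reactants: 6 dimethyl mesaconate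
Product: 7 (E)-2-methylbut-2-ene-1,4-diol
Conditions: iBu2AlH (4.4 equiv), CH2Cl2, −78 to 0 °C; aq. potassium sodium tartrate (KNaC4H4O6)
Reagents that add atoms: none
Why: Diisobutylaluminium hydride reduces both conjugated esters in the 1,2 sense to the allylic diol without touching the alkene, so the E geometry of mesaconate is carried into 7.

Step 4
Reactants: 7 (E)-2-methylbut-2-ene-1,4-diol
Product: 8 (E)-2-methylbut-2-ene-1,4-diyl bis(methyl carbonate)
Conditions: ClCO2Me (2.5 equiv), pyridine, DMAP (cat.), CH2Cl2, 0 °C to rt
Reagents that add atoms: methyl chloroformate, COC(Cl)=O
Why: Acylation of the two primary allylic alcohols by the chloroformate with pyridine as base is an ordinary carbonate formation that involves no allylic cation, so neither transposition nor E/Z change is expected, and the trans diol cannot close to a cyclic carbonate.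

Step 5
Reactants: 5 2-methyl-1-[2,4,6-trihydroxy-3-methyl-5-(3-methylbut-2-en-1-yl)phenyl]propan-1-one; 8 (E)-2-methylbut-2-ene-1,4-diyl bis(methyl carbonate)
Product: 10 (1R,3S,4R)-5-hydroxy-6-isobutyryl-4-methyl-1-prenyl-3-(prop-1-en-2-yl)bicyclo[3.2.1]oct-5-ene-7,8-dione (labels as above; isopropenyl exo), via dienone carbonate 9 (not isolated)
Conditions: Pd2(dba)3·CHCl3 (2.5 mol %), DACH-phenyl diphosphine [trans-N,N′-bis(2-diphenylphosphinobenzoyl)cyclohexane-1,2-diamine] (7.5 mol %, antipode chosen to give the 1R product), 8 (1.1 equiv, slow addition), degassed THF, rt to 40 °C, no added base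
Reagents that add atoms: none
Why: Proposed new method: zerovalent palladium ionises one carbonate of 8, the methoxide set free deprotonates 5, and the phenolate carbon C1 adds to the CH2 terminus of the π-allyl cation to give dienone 9; ionisation of the second carbonate then gives a syn π-allyl whose internal carbon C3 is attacked by C4 anti to palladium. The closest known reaction types are the palladium-catalysed dearomative double allylic alkylation of acylphloroglucinols with 2-methylenepropane-1,3-diyl bis-carbonates, which gives bicyclo[3.3.1]nonanes, and the [3+2] annulation of 1,3-dicarbonyl compounds with but-2-ene-1,4-diyl bis-carbonates. Ring C1–C2–C3–C4–C8 closes in the 5-exo mode on the π-allyl, the isopropenyl carbons staying outside the ring, and this closure should be the only practically irreversible event, since re-opening 10 would expel a non-aromatic dienolate whereas O-allylated and wrongly C-allylated dienones re-ionise to the aromatic phenolate (compare retro-allylation of allylated Meldrum's acids). C1 is set by ligand-controlled selection between the equilibrating enantiomers of 9 in the closure, C4 follows from C1 because the two-atom bridge can only span one face of the ring, and C3 is set by the π-allyl face the chiral ligand selects, the exo orientation keeping the isopropenyl group clear of the C5–C7 bridge. The step needs C1-to-CH2 and C4-to-CH regiochemistry and five- over seven-membered closure: the methyl-bearing C4 is the less hindered partner for the branched terminus, the isomeric π-allyl could close only by joining two fully substituted carbons, and the E geometry of 8 leads to the syn π-allyl, from which a seven-membered ring would hold an E alkene.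

Step 6
Reactants: 10 (1R,3S,4R)-5-hydroxy-6-isobutyryl-4-methyl-1-prenyl-3-(prop-1-en-2-yl)bicyclo[3.2.1]oct-5-ene-7,8-dione
Product: 11 (1R,3R,4R)-5-hydroxy-3-(2-hydroxypropan-2-yl)-6-isobutyryl-4-methyl-1-prenylbicyclo[3.2.1]oct-5-ene-7,8-dione (target; carbinol exo)
Conditions: Co(acac)2 (20 mol %), PhSiH3 (2 equiv), O2 (1 atm), iPrOH/THF, 0 °C to rt
Reagents that add atoms: dioxygen, O=O
Why: Mukaiyama hydration, in which hydrogen-atom transfer from the cobalt hydride should reach the unhindered CH2 of the 1,1-disubstituted alkene faster than the trisubstituted prenyl alkene, the tertiary radical is captured by O2 before it can add to the prenyl group, and reduction at cobalt by the silane gives the tertiary alcohol with C1, C3 and C4 untouched.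

Compound list
1 | 2,4,6-trihydroxytoluene (2-methylbenzene-1,3,5-triol) | Cc1c(O)cc(O)cc1O | starting material
2 | isobutyryl chloride | CC(C)C(Cl)=O | starting material
3 | 1-(2,4,6-trihydroxy-3-methylphenyl)-2-methylpropan-1-one | CC(C)C(=O)c1c(O)cc(O)c(C)c1O | intermediate
4 | prenyl bromide (1-bromo-3-methylbut-2-ene) | CC(C)=CCBr | starting material
5 | 2-methyl-1-[2,4,6-trihydroxy-3-methyl-5-(3-methylbut-2-en-1-yl)phenyl]propan-1-one | CC(C)=CCc1c(O)c(C)c(O)c(C(=O)C(C)C)c1O | intermediate
6 | dimethyl mesaconate (dimethyl (E)-2-methylbut-2-enedioate) | COC(=O)/C=C(C)/C(=O)OC | starting material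
7 | (E)-2-methylbut-2-ene-1,4-diol | OC/C=C(C)/CO | intermediate
8 | (E)-2-methylbut-2-ene-1,4-diyl bis(methyl carbonate) | COC(=O)OC/C=C(C)/COC(=O)OC | intermediate
9 | dienone carbonate: dearomatised 5 carrying on C1, beside the prenyl group, an (E)-4-(methoxycarbonyloxy)-3-methylbut-2-enyl chain; cyclohexadienone tautomer, C1 S as drawn, same spatial arrangement as C1 of 10 | CC(C)=CC[C@@]1(C/C=C(C)/COC(=O)OC)C(=O)C(C)=C(O)C(C(=O)C(C)C)=C1O | intermediate (not isolated)
10 | (1R,3S,4R)-5-hydroxy-6-isobutyryl-4-methyl-1-prenyl-3-(prop-1-en-2-yl)bicyclo[3.2.1]oct-5-ene-7,8-dione, isopropenyl exo; von Baeyer name (1R,5R,6S)-4-hydroxy-5-methyl-1-(3-methylbut-2-en-1-yl)-3-(2-methylpropanoyl)-6-(prop-1-en-2-yl)bicyclo[3.2.1]oct-3-ene-2,8-dione | CC(C)=CC[C@@]12C[C@@H](C(C)=C)[C@@](C)(C1=O)C(O)=C(C(=O)C(C)C)C2=O | intermediate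
11 | (1R,3R,4R)-5-hydroxy-3-(2-hydroxypropan-2-yl)-6-isobutyryl-4-methyl-1-prenylbicyclo[3.2.1]oct-5-ene-7,8-dione, carbinol exo; von Baeyer name (1R,5R,6R)-4-hydroxy-6-(2-hydroxypropan-2-yl)-5-methyl-1-(3-methylbut-2-en-1-yl)-3-(2-methylpropanoyl)bicyclo[3.2.1]oct-3-ene-2,8-dione | CC(C)=CC[C@@]12C[C@@H](C(C)(C)O)[C@@](C)(C1=O)C(O)=C(C(=O)C(C)C)C2=O | target

Total step count: 6. Longest linear sequence: 4 steps (1 → 3 → 5 → 10 → 11, or 6 → 7 → 8 → 10 → 11).

Steps most likely to fail

Step 5. The first bond may form through the other π-allyl (ionisation of the carbonate next to the methyl-bearing alkene carbon) or at C4, and return of these dienones to the arene may be too slow to correct them, so that constitutional isomers or seven-membered closure products accumulate. The same C–C ionisation could also move or remove the C1 prenyl group, and enantio-induction could be weak or erode if the closure itself reverses. The fallback is stepwise, uses known reaction types, sets out from 5 and comes back at 10. Commercial 2-methyl-2-vinyloxirane is opened with TiCl4 (CH2Cl2, −80 °C) in the known SN2′ sense to (E)-4-chloro-2-methylbut-2-en-1-ol F1, which methyl chloroformate and pyridine convert into (E)-4-chloro-2-methylbut-2-en-1-yl methyl carbonate F2. Alkylative dearomatisation of 5 with F2 (NaH, toluene, 0 °C to rt), the geminal C-alkylation known from lupulone-type compounds, should put the chain on the prenyl-bearing carbon and give the racemic dienone carbonate F3, which is isolated and purified so that the regiochemistry of the first bond is fixed before palladium is used. Intramolecular Tsuji–Trost alkylation of F3 with Pd2(dba)3 and the same chiral diphosphine then closes the ring to 10. Without the reversible first step the ligand acts by kinetic resolution, so at most half of F3 can become the wanted enantiomer and the rest is recovered.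

Step 6. Hydrogen-atom transfer may not discriminate well enough between the two alkenes, so that the prenyl group is hydrated too, or the tertiary radical may add to the prenyl alkene before oxygen capture. The fallback sets out from 10 and comes back at 11 by an ionic route. Hg(OAc)2 (1.05 equiv) in THF/H2O at 0 °C should add to the 1,1-disubstituted alkene much faster than to the trisubstituted one, giving the acetoxymercurio carbinol F4 (both epimers at the new carbinol carbon). Brief treatment with NaBH4 in aq. NaOH at 0 °C then removes mercury; the exposure is kept short to spare the hindered C8 ketone.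

Step 2. O-prenylation and a second, dearomatising prenylation at C1 or C4 may consume the phenolate. The fallback sets out from 3 and comes back at 5 without a new compound: Friedel–Crafts prenylation with 2-methylbut-3-en-2-ol and BF3·OEt2 in dioxane at rt attacks the free ring carbon through the 1,1-dimethylallyl cation, which avoids phenolate chemistry altogether.

Further compounds
F1 | step 5 | (E)-4-chloro-2-methylbut-2-en-1-ol | OC/C(C)=C/CCl
F2 | step 5 | (E)-4-chloro-2-methylbut-2-en-1-yl methyl carbonate | COC(=O)OC/C(C)=C/CCl
F3 | step 5 | racemic dienone carbonate (racemate of 9) | CC(C)=CCC1(C/C=C(C)/COC(=O)OC)C(=O)C(C)=C(O)C(C(=O)C(C)C)=C1O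
F4 | step 6 | acetoxymercurio carbinol, 10 with C3 carrying C(OH)(CH3)CH2HgOAc, both epimers at the carbinol carbon | CC(C)=CC[C@@]12C[C@@H](C(C)(O)C[Hg]OC(C)=O)[C@@](C)(C1=O)C(O)=C(C(=O)C(C)C)C2=O
F0 | step 2 | none | none
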